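**Retrosynthetic overview**
1. Target 20 comes from acid 19 by fluoride cleavage of two aryl silyl ethers; no ester hydrolysis and no hydrogenation is needed near the prenyl alkenes.
2. Key disconnection of 19: the ring A bonds C6–CH2 (arylethyl arm) and C1–CO2H are cut together. C1 and C6 are vicinal and C1 sits next to the methoxy-bearing C2, which is the pattern a 3-methoxyaryne (C1≡C6, OMe on C2) leaves after a carbon nucleophile adds at the distal carbon C6 and CO2 takes the OMe-flanked carbanion at C1. This gives aryl triflate 10, Grignard reagent 14 and CO2 15.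
3. Triflate 10 comes from 5-methoxyresorcinol 1: bis-MOM ether, two successive directed ortho-lithiation/prenylations (ring A C5, then C3), MOM removal, triflation of the less hindered phenol (C6–O), silylation of the prenyl-flanked phenol (C4–O).
4. Grignard reagent 14 comes from tyrosol 11: HBr, TBSCl, Mg.
5. No ring is formed at any stage; ring A is carried in from 1 and ring B from 11.

Key step: step 10

Remark on the chemistry: ring A is numbered from the carboxyl carbon (C1 CO2H, C2 OMe, C3 prenyl, C4 OH, C5 prenyl, C6 arylethyl). The target has no stereocentre and no stereogenic alkene, so no stereocontrol is required.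

**Route**

Step 1
Reactants: 1 5-methoxyresorcinol
Product: 2 1-methoxy-3,5-bis(methoxymethoxy)benzene
Conditions: NaH (2.5 equiv), MOMCl (2.4 equiv), DMF, 0 → 25 °C
Reagents that add atoms: chloromethyl methyl ether (MOMCl), COCCl
Why: Double Williamson O-alkylation of the two phenoxides gives the bis-acetal, whose OMOM groups are strong directing groups for the ortho-lithiations that follow.

Step 2
Reactants: 2 1-methoxy-3,5-bis(methoxymethoxy)benzene; 3 prenyl bromide (1-bromo-3-methylbut-2-ene)
Product: 5 5-methoxy-1,3-bis(methoxymethoxy)-2-(3-methylbut-2-enyl)benzene, via aryllithium 4 (not isolated)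
Conditions: n-BuLi (1.1 equiv), THF, 0 → 25 °C; then CuI (10 mol %), 3 (1.3 equiv), −78 → 25 °C
Reagents that add atoms: none
Why: Directed ortho-metalation removes the hydrogen between the two OMOM groups (the doubly coordinated, most acidic site), and copper-catalysed SN2 alkylation of the aryllithium at the primary carbon of the allylic bromide places the future C5 prenyl group.

Step 3
Reactants: 5 5-methoxy-1,3-bis(methoxymethoxy)-2-(3-methylbut-2-enyl)benzene; 3 prenyl bromide
Product: 7 1-methoxy-3,5-bis(methoxymethoxy)-2,4-bis(3-methylbut-2-enyl)benzene, via aryllithium 6 (not isolated)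
Conditions: n-BuLi (1.2 equiv), TMEDA (1.2 equiv), THF, −20 → 0 °C; then CuI (10 mol %), 3 (1.4 equiv), −78 → 25 °C
Reagents that add atoms: none
Why: A second directed ortho-metalation can give only one regioisomer because the two remaining ring hydrogens of symmetric 5 are equivalent and each lies between OMOM and OMe, where ring lithiation should be kinetically preferred over removal of a benzylic-allylic hydrogen; alkylation as in step 2 installs the future C3 prenyl group.

Step 4
Reactants: 7 1-methoxy-3,5-bis(methoxymethoxy)-2,4-bis(3-methylbut-2-enyl)benzene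
Product: 8 5-methoxy-2,4-bis(3-methylbut-2-enyl)benzene-1,3-diol
Conditions: HCl (1.25 M in MeOH), 0 → 25 °C
Reagents that add atoms: none
Why: Acid-catalysed acetal exchange with methanol cleaves both MOM ethers, and dilute acid at or below room temperature is chosen so that the ortho-prenyl phenols are not cyclised to chromans.

Step 5
Reactants: 8 5-methoxy-2,4-bis(3-methylbut-2-enyl)benzene-1,3-diol
Product: 9 3-hydroxy-5-methoxy-2,4-bis(3-methylbut-2-enyl)phenyl trifluoromethanesulfonate
Conditions: PhNTf2 (1.05 equiv), Et3N (2 equiv), CH2Cl2, 0 → 25 °C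
Reagents that add atoms: N-phenylbis(trifluoromethanesulfonimide), O=S(=O)(N(c1ccccc1)S(=O)(=O)C(F)(F)F)C(F)(F)F
Why: Site-selective O-sulfonylation with the bulky, mild triflimide should take the phenol that has one ortho substituent (prenyl and H as neighbours) and leave the phenol buried between two prenyl groups.

Step 6
Reactants: 9 3-hydroxy-5-methoxy-2,4-bis(3-methylbut-2-enyl)phenyl trifluoromethanesulfonate
Product: 10 3-(tert-butyldimethylsilyloxy)-5-methoxy-2,4-bis(3-methylbut-2-enyl)phenyl trifluoromethanesulfonate
Conditions: TBSOTf (1.5 equiv), 2,6-lutidine (2.5 equiv), CH2Cl2, 0 → 25 °C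
Reagents that add atoms: tert-butyldimethylsilyl trifluoromethanesulfonate, CC(C)(C)[Si](C)(C)OS(=O)(=O)C(F)(F)F
Why: O-silylation with the highly electrophilic silyl triflate under lutidine buffering is the standard answer to a di-ortho-substituted phenol, and the aryl triflate and alkenes are inert to it.

Step 7
Reactants: 11 tyrosol (4-(2-hydroxyethyl)phenol)
Product: 12 4-(2-bromoethyl)phenol
Conditions: 48% aq HBr, 90 °C
Reagents that add atoms: hydrogen bromide, Br
Why: SN2 displacement of the protonated primary alcohol by bromide converts only the aliphatic hydroxyl, the phenol being inert to HBr.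

Step 8
Reactants: 12 4-(2-bromoethyl)phenol
Product: 13 tert-butyl[4-(2-bromoethyl)phenoxy]dimethylsilane
Conditions: TBSCl (1.2 equiv), imidazole (2.2 equiv), DMF, 0 → 25 °C
Reagents that add atoms: tert-butyldimethylsilyl chloride, CC(C)(C)[Si](C)(C)Cl
Why: Imidazole-promoted O-silylation protects the phenol under conditions too weakly basic to trigger phenoxide participation at the primary bromide.

Step 9
Reactants: 13 tert-butyl[4-(2-bromoethyl)phenoxy]dimethylsilane
Product: 14 {2-[4-(tert-butyldimethylsilyloxy)phenyl]ethyl}magnesium bromide (kept as a titrated THF solution)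
Conditions: Mg turnings (1.5 equiv), I2 (cat.), THF, 25 → 45 °C, slow addition of 13
Reagents that add atoms: magnesium, [Mg]
Why: Grignard formation by oxidative insertion of magnesium into the primary C–Br bond, to which the aryl silyl ether is inert; slow addition limits Wurtz coupling.

Step 10
Reactants: 10 3-(tert-butyldimethylsilyloxy)-5-methoxy-2,4-bis(3-methylbut-2-enyl)phenyl trifluoromethanesulfonate; 14 {2-[4-(tert-butyldimethylsilyloxy)phenyl]ethyl}magnesium bromide; 15 carbon dioxide
Product: 19 4-(tert-butyldimethylsilyloxy)-6-{2-[4-(tert-butyldimethylsilyloxy)phenyl]ethyl}-2-methoxy-3,5-bis(3-methylbut-2-enyl)benzoic acid, via magnesiated triflate 16 (not isolated), via aryne 17 (not isolated), via arylmagnesium adduct 18 (not isolated)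
Conditions: 14 (3 equiv), THF, −30 °C; TMPMgCl·LiCl (1.3 equiv), −30 → 25 °C; then CO2 gas (15), −20 → 0 °C; 1 M aq HCl, 0 °C
Reagents that add atoms: none
Why: TMPMgCl·LiCl magnesiates the only ring C–H of 10, the C1–H acidified by the flanking triflate and methoxy groups, to give 16, which on warming loses magnesium triflate by β-elimination and releases the C1≡C6 aryne 17. The closest known reaction type is the three-component aryne coupling in which a Grignard reagent carbomagnesiates a 3-alkoxyaryne generated from an ortho-metalated aryl sulfonate and the new arylmagnesium is trapped by an electrophile, as in the classical preparation of 2-alkyl-6-methoxybenzoic acids from 3-methoxybenzyne, an organometallic reagent and CO2. The C2 methoxy group polarises and distorts the aryne so that the distal carbon C6 is the electrophilic terminus, and attack of 14 there leaves the carbanion at C1, where the ortho oxygen stabilises it inductively and chelates magnesium in 18. This electronic bias has to override the shielding of C6 by the C5 prenyl group, and it should, because C1 is itself flanked by the methoxy group and addition there would put the anion away from oxygen. Carboxylation of 18 with CO2 and acidification then give 19, so the C6–CH2 and C1–CO2H bonds are formed in one flask, with no ring closure and no new stereocentre. Chemoselectivity rests on the inertness of silyl ethers, trisubstituted alkenes and the aryl methyl ether to both magnesium reagents, and on keeping 14 in excess while the aryne is released, so that carbomagnesiation outruns a thia-Fries shift of 16, amide addition and β-hydride transfer.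

Step 11
Reactants: 19 4-(tert-butyldimethylsilyloxy)-6-{2-[4-(tert-butyldimethylsilyloxy)phenyl]ethyl}-2-methoxy-3,5-bis(3-methylbut-2-enyl)benzoic acid
Product: 20 4-hydroxy-6-[2-(4-hydroxyphenyl)ethyl]-2-methoxy-3,5-bis(3-methylbut-2-enyl)benzoic acid
Conditions: Bu4NF (4 equiv), THF, 0 → 25 °C; then 0.5 M aq HCl to pH 4, 0 °C
Reagents that add atoms: none
Why: Fluoride-induced cleavage of both aryl Si–O bonds (driven by the strong Si–F bond) frees the two phenols, and cold, weakly acidic work-up returns the carboxylic acid without chroman formation or decarboxylation.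

**Compound list**
1 | 5-methoxyresorcinol | COc1cc(O)cc(O)c1 | starting material
2 | 1-methoxy-3,5-bis(methoxymethoxy)benzene | COCOc1cc(OC)cc(OCOC)c1 | intermediate
3 | prenyl bromide (1-bromo-3-methylbut-2-ene) | CC(C)=CCBr | starting material
4 | [4-methoxy-2,6-bis(methoxymethoxy)phenyl]lithium | [Li]c1c(OCOC)cc(OC)cc1OCOC | intermediate
5 | 5-methoxy-1,3-bis(methoxymethoxy)-2-(3-methylbut-2-enyl)benzene | COCOc1cc(OC)cc(OCOC)c1CC=C(C)C | intermediate
6 | [6-methoxy-2,4-bis(methoxymethoxy)-3-(3-methylbut-2-enyl)phenyl]lithium | [Li]c1c(OC)cc(OCOC)c(CC=C(C)C)c1OCOC | intermediate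
7 | 1-methoxy-3,5-bis(methoxymethoxy)-2,4-bis(3-methylbut-2-enyl)benzene | COc1cc(OCOC)c(CC=C(C)C)c(OCOC)c1CC=C(C)C | intermediate
8 | 5-methoxy-2,4-bis(3-methylbut-2-enyl)benzene-1,3-diol | COc1cc(O)c(CC=C(C)C)c(O)c1CC=C(C)C | intermediate
9 | 3-hydroxy-5-methoxy-2,4-bis(3-methylbut-2-enyl)phenyl trifluoromethanesulfonate | COc1cc(OS(=O)(=O)C(F)(F)F)c(CC=C(C)C)c(O)c1CC=C(C)C | intermediate
10 | 3-(tert-butyldimethylsilyloxy)-5-methoxy-2,4-bis(3-methylbut-2-enyl)phenyl trifluoromethanesulfonate | COc1cc(OS(=O)(=O)C(F)(F)F)c(CC=C(C)C)c(O[Si](C)(C)C(C)(C)C)c1CC=C(C)C | intermediate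
11 | tyrosol (4-(2-hydroxyethyl)phenol) | OCCc1ccc(O)cc1 | starting material
12 | 4-(2-bromoethyl)phenol | BrCCc1ccc(O)cc1 | intermediate
13 | tert-butyl[4-(2-bromoethyl)phenoxy]dimethylsilane | BrCCc1ccc(O[Si](C)(C)C(C)(C)C)cc1 | intermediate
14 | {2-[4-(tert-butyldimethylsilyloxy)phenyl]ethyl}magnesium bromide | Br[Mg]CCc1ccc(O[Si](C)(C)C(C)(C)C)cc1 | intermediate
15 | carbon dioxide | O=C=O | starting material
16 | [4-(tert-butyldimethylsilyloxy)-2-methoxy-3,5-bis(3-methylbut-2-enyl)-6-(trifluoromethanesulfonyloxy)phenyl]magnesium chloride | COc1c([Mg]Cl)c(OS(=O)(=O)C(F)(F)F)c(CC=C(C)C)c(O[Si](C)(C)C(C)(C)C)c1CC=C(C)C | intermediate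
17 | 5-(tert-butyldimethylsilyloxy)-3-methoxy-4,6-bis(3-methylbut-2-enyl)-1,2-didehydrobenzene (aryne) | COC1=C(CC=C(C)C)C(O[Si](C)(C)C(C)(C)C)=C(CC=C(C)C)C#C1 | intermediate
18 | [4-(tert-butyldimethylsilyloxy)-6-{2-[4-(tert-butyldimethylsilyloxy)phenyl]ethyl}-2-methoxy-3,5-bis(3-methylbut-2-enyl)phenyl]magnesium bromide | COc1c([Mg]Br)c(CCc2ccc(O[Si](C)(C)C(C)(C)C)cc2)c(CC=C(C)C)c(O[Si](C)(C)C(C)(C)C)c1CC=C(C)C | intermediate
19 | 4-(tert-butyldimethylsilyloxy)-6-{2-[4-(tert-butyldimethylsilyloxy)phenyl]ethyl}-2-methoxy-3,5-bis(3-methylbut-2-enyl)benzoic acid | OC(=O)c1c(OC)c(CC=C(C)C)c(O[Si](C)(C)C(C)(C)C)c(CC=C(C)C)c1CCc1ccc(O[Si](C)(C)C(C)(C)C)cc1 | intermediate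
20 | 4-hydroxy-6-[2-(4-hydroxyphenyl)ethyl]-2-methoxy-3,5-bis(3-methylbut-2-enyl)benzoic acid | COc1c(CC=C(C)C)c(O)c(CC=C(C)C)c(CCc2ccc(O)cc2)c1C(=O)O | target

**Step count and risks**

Total step count: 11. Longest linear sequence: 8 steps (steps 1–6, 10, 11); the tyrosol branch (steps 7–9) joins at step 10.

Steps most likely to fail:

Step 10. Several processes can divert it. The magnesiated triflate may undergo O-to-C migration of the triflyl group (anionic thia-Fries shift) instead of β-elimination. The nucleophile may add at C1 if the C5 prenyl group shields C6 more than expected. The Grignard reagent may deliver a β-hydride to the aryne or attack the sulfonyl sulfur. The arylmagnesium adduct may be protonated by the liberated amine before CO2 arrives. The fallback sets out from triflate 10 and Grignard reagent 14 and returns at acid 19 without any aryne. Transmetalation of 14 with ZnCl2 in THF gives the alkylzinc chloride F1, and Negishi coupling of it with 10 at C6 (Pd(OAc)2, SPhos, THF, 50 °C) should give the pentasubstituted arene F2 with C1–H intact. Vilsmeier–Haack formylation (POCl3, DMF, 0 → 40 °C) at C1, the only free ring position and one activated by the ortho methoxy and para silyloxy groups, should give the aldehyde F3. Pinnick oxidation (NaClO2, NaH2PO4, excess 2-methylbut-2-ene, t-BuOH/H2O) then leads to 19.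

Step 5. Steric discrimination between the two phenols may be incomplete, leading to triflation at the prenyl-flanked oxygen or to double triflation. The fallback sets out from diol 8 and returns at triflate 10 by selective deprotection instead of selective functionalisation. Exhaustive silylation (TBSOTf, 2,6-lutidine) gives the bis-silyl ether F4. Mild basic desilylation (Cs2CO3, DMF/H2O, 25 °C) should remove only the silyl group on the oxygen with one ortho substituent, because attack at silicon between two prenyl groups is much slower, giving the phenol F5. Triflation of this single free phenol (Tf2O, pyridine, CH2Cl2, 0 °C) gives 10.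

Step 3. Deprotonation may occur at the benzylic-allylic CH2 of the existing prenyl group instead of at the ring, or alkylation of the crowded aryllithium may be sluggish. The fallback sets out from 5 and returns at diol 8 by a Claisen route. Partial acid methanolysis of symmetric 5 (p-TsOH, MeOH, stopped near half conversion, unchanged 5 recycled) gives the mono-phenol F6; either MOM group gives the same compound. Pd(PPh3)4-catalysed decarboxylative O-allylation with tert-butyl 2-methylbut-3-en-2-yl carbonate gives the aryl 1,1-dimethylallyl ether F7. Aromatic Claisen rearrangement (Eu(fod)3 cat., CHCl3, 60 °C) transfers the allyl unit with inversion to the only free ortho carbon and so creates the second 3-methylbut-2-enyl group in the phenol F8. Removal of the remaining MOM group (HCl, MeOH, 0 → 25 °C) gives 8.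

**Further compounds**
F1 | step 10 | chloro{2-[4-(tert-butyldimethylsilyloxy)phenyl]ethyl}zinc | Cl[Zn]CCc1ccc(O[Si](C)(C)C(C)(C)C)cc1
F2 | step 10 | tert-butyl[3-{2-[4-(tert-butyldimethylsilyloxy)phenyl]ethyl}-5-methoxy-2,6-bis(3-methylbut-2-enyl)phenoxy]dimethylsilane | COc1cc(CCc2ccc(O[Si](C)(C)C(C)(C)C)cc2)c(CC=C(C)C)c(O[Si](C)(C)C(C)(C)C)c1CC=C(C)C
F3 | step 10 | 4-(tert-butyldimethylsilyloxy)-6-{2-[4-(tert-butyldimethylsilyloxy)phenyl]ethyl}-2-methoxy-3,5-bis(3-methylbut-2-enyl)benzaldehyde | O=Cc1c(OC)c(CC=C(C)C)c(O[Si](C)(C)C(C)(C)C)c(CC=C(C)C)c1CCc1ccc(O[Si](C)(C)C(C)(C)C)cc1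
F4 | step 5 | 1-methoxy-3,5-bis(tert-butyldimethylsilyloxy)-2,4-bis(3-methylbut-2-enyl)benzene | COc1cc(O[Si](C)(C)C(C)(C)C)c(CC=C(C)C)c(O[Si](C)(C)C(C)(C)C)c1CC=C(C)C
F5 | step 5 | 3-(tert-butyldimethylsilyloxy)-5-methoxy-2,4-bis(3-methylbut-2-enyl)phenol | COc1cc(O)c(CC=C(C)C)c(O[Si](C)(C)C(C)(C)C)c1CC=C(C)C
F6 | step 3 | 5-methoxy-3-(methoxymethoxy)-2-(3-methylbut-2-enyl)phenol | COCOc1cc(OC)cc(O)c1CC=C(C)C
F7 | step 3 | 5-methoxy-1-(methoxymethoxy)-3-(2-methylbut-3-en-2-yloxy)-2-(3-methylbut-2-enyl)benzene | COCOc1cc(OC)cc(OC(C)(C)C=C)c1CC=C(C)C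
F8 | step 3 | 3-methoxy-5-(methoxymethoxy)-2,6-bis(3-methylbut-2-enyl)phenol | COCOc1cc(OC)c(CC=C(C)C)c(O)c1CC=C(C)C
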